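## Retrosynthetic overview

1. The target comes from one acid treatment that opens an oxolane ketal and removes an aryl silyl ether; the C5 ketone comes from oxidation of a carbinol made by joining C4–C5: an (E)-allylbarium carrying the arene (C1–C4) adds to a (Z)-enal (C5–C16).
2. The (Z)-enal comes from a B-alkyl Suzuki coupling (C7–C8, fixes 6Z) of a C8–C16 terminal alkene with (Z)-3-iodobut-2-en-1-ol.
3. Key step, C12–O bond: the C15 hydroxyl relays O2 to its δ-CH2 (1,5-hydrogen transfer) to give the 12-ketone; the C15–O bond comes from hydration, and C11 is bought with (S)-citronellal.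
4. The aryl C1–C4 unit comes from SN2′ arylation of isoprene monoxide; the phenol C–O bond comes from C–H borylation/oxidation of 2-bromo-6-methylanisole.
5. Rings: the benzene ring is bought; the only ring made is the oxolane ketal (step 4), which is opened again in step 14.

Assumption: (S)-(−)-citronellal is used at its commercial enantiomeric purity (about 97% ee or better), which the target inherits. Chain atoms are called C1–C16 as in the target name (C1 benzylic CH2, C5 and C12 carbonyls, C11 stereocentre, C15 carbinol carbon).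

## Route

Step 1
Reactants: 1 (3S)-3,7-dimethyloct-6-enal [(S)-citronellal]
Product: 2 (4S)-4,8-dimethylnona-1,7-diene
Conditions: Ph3PCH3Br, KOt-Bu, THF, 0 °C → rt
Reagents that add atoms: methyltriphenylphosphonium bromide, C[P+](c1ccccc1)(c1ccccc1)c1ccccc1.[Br-]
Why: Wittig methylenation turns the aldehyde carbon (C9) into a terminal alkene and adds C8; the C11 stereocentre comes from the chiral pool, sits β to the carbonyl and is not touched.

Step 2
Reactants: 2 (4S)-4,8-dimethylnona-1,7-diene
Product: 3 (6S)-2,6-dimethylnon-8-en-2-ol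
Conditions: Mn(dpm)3 (3 mol%; dpm = 2,2,6,6-tetramethylheptane-3,5-dionate), PhSiH3, O2 (1 atm), i-PrOH, 0 °C → rt
Reagents that add atoms: dioxygen, O=O
Why: Mukaiyama hydration (metal-hydride hydrogen-atom transfer, then O2 capture) is Markovnikov and markedly faster at the trisubstituted alkene (tertiary radical) than at the vinyl group, so the C15 tertiary alcohol forms and no stereocentre is made.

Step 3
Reactants: 3 (6S)-2,6-dimethylnon-8-en-2-ol
Product: 5 (4R)-8-hydroxy-4,8-dimethylnon-1-en-5-one, via δ-hydroperoxide 4 (not isolated)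
Conditions: CeCl3 (5 mol%), n-Bu4NCl (15 mol%), O2 (1 atm), MeCN, 400 nm LED, 20 °C, to about 75% conversion; then Ac2O, pyridine, 0 °C
Reagents that add atoms: dioxygen, O=O
Why: Proposed new method: aerobic δ-C–H ketonization of a tertiary alkanol by cerium photocatalysis with a 1,5-hydrogen-transfer relay — O2 oxidizes the photoexcited trivalent cerium chloride complex to start the cycle, 3 binds tetravalent cerium as an alkoxide, 400 nm ligand-to-metal charge transfer releases the C15–O radical and trivalent cerium, the O radical takes a hydrogen from C12 through a six-membered transition state (the only δ-CH2; the tertiary C11–H would need a seven-membered one), O2 traps the C12 radical, trivalent cerium reduces the peroxyl radical to hydroperoxide 4 and returns to the tetravalent state, and Ac2O/pyridine dehydrates 4 (Kornblum–DeLaMare type) to ketone 5, so the C12–O bond comes from O2 and is placed by the C15 hydroxyl while C11 is never planar and keeps its configuration; the closest known reactions are the cerium-photocatalysed δ-C–H amination of alkanols with azodicarboxylates, the Barton nitrite photolysis and hypoiodite δ-etherification, none of which gives the δ-ketone with O2.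

Step 4
Reactants: 5 (4R)-8-hydroxy-4,8-dimethylnon-1-en-5-one
Product: 6 2-methoxy-5,5-dimethyl-2-[(2R)-pent-4-en-2-yl]oxolane (both epimers at the ketal carbon)
Conditions: MeOH, PPTS (5 mol%), 3 Å MS, rt
Reagents that add atoms: methanol, CO
Why: acid-catalysed mixed ketalization of the γ-hydroxy ketone (hemiketal, oxocarbenium ion, methanol capture) masks ketone and tertiary alcohol in one oxolane ring for the borane and organobarium steps, and the mild acid does not enolize C11.

Step 5
Reactants: 7 but-2-yn-1-ol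
Product: 9 (2Z)-3-iodobut-2-en-1-ol, via cyclic alkenylalanate 8 (not isolated)
Conditions: NaAlH2(OCH2CH2OMe)2, THF, 0 °C → rt; then I2, −78 → 0 °C
Reagents that add atoms: iodine, [I][I]
Why: hydroxyl-directed trans-hydroalumination puts aluminium on C3 cis to the CH2O group in a five-membered alanate, and iodinolysis with retention gives the Z iodide.

Step 6
Reactants: 6 2-methoxy-5,5-dimethyl-2-[(2R)-pent-4-en-2-yl]oxolane; 9 (2Z)-3-iodobut-2-en-1-ol
Product: 11 (2Z,7R)-7-(2-methoxy-5,5-dimethyloxolan-2-yl)-3-methyloct-2-en-1-ol, via alkyl-9-BBN borane 10 (not isolated)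
Conditions: 9-BBN, THF, rt; then 9, PdCl2(dppf) (5 mol%), AsPh3, Cs2CO3, DMF/H2O, rt
Reagents that add atoms: none
Why: anti-Markovnikov hydroboration of the vinyl group and B-alkyl Suzuki–Miyaura coupling (zerovalent palladium cycle) form C7–C8 with retention at the vinyl iodide, so C5 and C8 end up cis (6Z); the ketal is inert to borane and aqueous base.

Step 7
Reactants: 11 (2Z,7R)-7-(2-methoxy-5,5-dimethyloxolan-2-yl)-3-methyloct-2-en-1-ol
Product: 12 (2Z,7R)-7-(2-methoxy-5,5-dimethyloxolan-2-yl)-3-methyloct-2-enal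
Conditions: MnO2, CH2Cl2, rt
Reagents that add atoms: none
Why: MnO2 oxidation of an allylic alcohol runs under neutral conditions that spare the ketal; the Z geometry is kept if the enal is used at once.

Step 8
Reactants: 13 1-bromo-2-methoxy-3-methylbenzene (2-bromo-6-methylanisole)
Product: 15 3-bromo-4-methoxy-5-methylphenol, via aryl pinacol boronate 14 (not isolated)
Conditions: [Ir(OMe)(cod)]2 (1.5 mol%), dtbpy (3 mol%), HBpin, hexane, rt → 50 °C; then KHSO5, acetone/H2O, rt
Reagents that add atoms: potassium peroxymonosulfate, [K+].[O-]S(=O)(=O)OO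
Why: iridium-catalysed C–H borylation is sterically controlled and goes to the only C–H without an ortho substituent (para to OMe) of this 1,2,3-trisubstituted arene, and KHSO5 oxidizes C–B to C–O at the same carbon.

Step 9
Reactants: 15 3-bromo-4-methoxy-5-methylphenol
Product: 16 (3-bromo-4-methoxy-5-methylphenoxy)(tert-butyl)dimethylsilane
Conditions: TBSCl, imidazole, CH2Cl2, rt
Reagents that add atoms: tert-butyldimethylsilyl chloride, CC(C)(C)[Si](C)(C)Cl
Why: silylation protects the phenol against the Grignard, organobarium and periodinane steps.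

Step 10
Reactants: 16 (3-bromo-4-methoxy-5-methylphenoxy)(tert-butyl)dimethylsilane; 17 2-ethenyl-2-methyloxirane (isoprene monoxide, racemic)
Product: 19 (2E)-4-[5-(tert-butyldimethylsilyloxy)-2-methoxy-3-methylphenyl]-2-methylbut-2-en-1-ol, via arylmagnesium bromide 18 (not isolated)
Conditions: Mg, THF, 40 °C; then CuI (10 mol%), 17, THF, −30 → 0 °C
Reagents that add atoms: none
Why: copper-catalysed anti-SN2′ opening of the vinyl oxirane by the aryl Grignard reagent through the s-trans conformer forms Ar–C1 and the (E)-trisubstituted alkene (about 9:1; the minor Z isomer is removed by chromatography).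

Step 11
Reactants: 19 (2E)-4-[5-(tert-butyldimethylsilyloxy)-2-methoxy-3-methylphenyl]-2-methylbut-2-en-1-ol
Product: 20 tert-butyl{3-[(2E)-4-chloro-3-methylbut-2-en-1-yl]-4-methoxy-5-methylphenoxy}dimethylsilane
Conditions: PPh3, N-chlorosuccinimide, THF, 0 °C → rt
Reagents that add atoms: N-chlorosuccinimide, O=C1CCC(=O)N1Cl
Why: Appel-type chlorination (alkoxyphosphonium ion, SN2 by chloride) converts the primary allylic alcohol without allylic shift or loss of E geometry.

Step 12
Reactants: 20 tert-butyl{3-[(2E)-4-chloro-3-methylbut-2-en-1-yl]-4-methoxy-5-methylphenoxy}dimethylsilane; 12 (2Z,7R)-7-(2-methoxy-5,5-dimethyloxolan-2-yl)-3-methyloct-2-enal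
Product: 22 (2E,6Z,11R)-1-[5-(tert-butyldimethylsilyloxy)-2-methoxy-3-methylphenyl]-11-(2-methoxy-5,5-dimethyloxolan-2-yl)-3,7-dimethyldodeca-2,6-dien-5-ol (epimers at C5 and the ketal carbon), via allylbarium chloride 21 (not isolated)
Conditions: Ba (from BaI2, Li, biphenyl), THF, −78 °C; then 12, −78 °C
Reagents that add atoms: none
Why: Yamamoto-type allylbarium addition: the allylbarium keeps its E geometry at −78 °C and attacks the aldehyde 1,2 with its unsubstituted α-carbon (C4), giving the linear 2E,6Z skipped dienol; the uncontrolled C5 carbinol centre is removed in step 13.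

Step 13
Reactants: 22 (2E,6Z,11R)-1-[5-(tert-butyldimethylsilyloxy)-2-methoxy-3-methylphenyl]-11-(2-methoxy-5,5-dimethyloxolan-2-yl)-3,7-dimethyldodeca-2,6-dien-5-ol
Product: 23 (2E,6Z,11R)-1-[5-(tert-butyldimethylsilyloxy)-2-methoxy-3-methylphenyl]-11-(2-methoxy-5,5-dimethyloxolan-2-yl)-3,7-dimethyldodeca-2,6-dien-5-one (both ketal epimers)
Conditions: Dess–Martin periodinane, NaHCO3, CH2Cl2, 0 °C
Reagents that add atoms: none
Why: buffered Dess–Martin oxidation gives the C5 ketone without base, so the 2E alkene does not move into conjugation and the 6Z enone is kept.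

Step 14
Reactants: 23 (2E,6Z,11R)-1-[5-(tert-butyldimethylsilyloxy)-2-methoxy-3-methylphenyl]-11-(2-methoxy-5,5-dimethyloxolan-2-yl)-3,7-dimethyldodeca-2,6-dien-5-one
Product: 24 (2E,6Z,11R)-15-hydroxy-1-(5-hydroxy-2-methoxy-3-methylphenyl)-3,7,11,15-tetramethylhexadeca-2,6-diene-5,12-dione
Conditions: aq. HF (48%), MeCN, 0 °C → rt
Reagents that add atoms: water, O
Why: one mildly acidic fluoride treatment hydrolyses the methyl ketal (oxocarbenium ion, water) to the γ-hydroxy ketone and cleaves the aryl silyl ether; both ketal epimers converge, and the conditions are too mild to enolize C11 or isomerize the enones.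

## Compound list

1 | (3S)-3,7-dimethyloct-6-enal [(S)-citronellal] | O=CC[C@@H](C)CCC=C(C)C | starting material
2 | (4S)-4,8-dimethylnona-1,7-diene | C=CC[C@@H](C)CCC=C(C)C | intermediate
3 | (6S)-2,6-dimethylnon-8-en-2-ol | C=CC[C@@H](C)CCCC(C)(C)O | intermediate
4 | (6R)-5-hydroperoxy-2,6-dimethylnon-8-en-2-ol (both C5 epimers) | C=CC[C@@H](C)C(OO)CCC(C)(C)O | intermediate
5 | (4R)-8-hydroxy-4,8-dimethylnon-1-en-5-one | C=CC[C@@H](C)C(=O)CCC(C)(C)O | intermediate
6 | 2-methoxy-5,5-dimethyl-2-[(2R)-pent-4-en-2-yl]oxolane (both ketal epimers) | C=CC[C@@H](C)C1(OC)CCC(C)(C)O1 | intermediate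
7 | but-2-yn-1-ol | CC#CCO | starting material
8 | sodium 2,2-bis(2-methoxyethoxy)-3-methyl-2,5-dihydro-1,2-oxaluminol-2-uide (cyclic alkenylalanate) | [Na+].CC1=CCO[Al-]1(OCCOC)OCCOC | intermediate
9 | (2Z)-3-iodobut-2-en-1-ol | C/C(I)=C/CO | intermediate
10 | 9-[(4R)-4-(2-methoxy-5,5-dimethyloxolan-2-yl)pentyl]-9-borabicyclo[3.3.1]nonane | C1CC2CCCC(C1)B2CCC[C@@H](C)C1(OC)CCC(C)(C)O1 | intermediate
11 | (2Z,7R)-7-(2-methoxy-5,5-dimethyloxolan-2-yl)-3-methyloct-2-en-1-ol | OC/C=C(/C)CCC[C@@H](C)C1(OC)CCC(C)(C)O1 | intermediate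
12 | (2Z,7R)-7-(2-methoxy-5,5-dimethyloxolan-2-yl)-3-methyloct-2-enal | O=C/C=C(/C)CCC[C@@H](C)C1(OC)CCC(C)(C)O1 | intermediate
13 | 1-bromo-2-methoxy-3-methylbenzene | COc1c(C)cccc1Br | starting material
14 | 2-(3-bromo-4-methoxy-5-methylphenyl)-4,4,5,5-tetramethyl-1,3,2-dioxaborolane | COc1c(C)cc(cc1Br)B1OC(C)(C)C(C)(C)O1 | intermediate
15 | 3-bromo-4-methoxy-5-methylphenol | COc1c(C)cc(O)cc1Br | intermediate
16 | (3-bromo-4-methoxy-5-methylphenoxy)(tert-butyl)dimethylsilane | COc1c(C)cc(O[Si](C)(C)C(C)(C)C)cc1Br | intermediate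
17 | 2-ethenyl-2-methyloxirane (isoprene monoxide, racemic) | CC1(C=C)CO1 | starting material
18 | [5-(tert-butyldimethylsilyloxy)-2-methoxy-3-methylphenyl]magnesium bromide | COc1c(C)cc(O[Si](C)(C)C(C)(C)C)cc1[Mg]Br | intermediate
19 | (2E)-4-[5-(tert-butyldimethylsilyloxy)-2-methoxy-3-methylphenyl]-2-methylbut-2-en-1-ol | COc1c(C)cc(O[Si](C)(C)C(C)(C)C)cc1C/C=C(\C)CO | intermediate
20 | tert-butyl{3-[(2E)-4-chloro-3-methylbut-2-en-1-yl]-4-methoxy-5-methylphenoxy}dimethylsilane | COc1c(C)cc(O[Si](C)(C)C(C)(C)C)cc1C/C=C(\C)CCl | intermediate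
21 | {(2E)-4-[5-(tert-butyldimethylsilyloxy)-2-methoxy-3-methylphenyl]-2-methylbut-2-en-1-yl}barium chloride | COc1c(C)cc(O[Si](C)(C)C(C)(C)C)cc1C/C=C(\C)C[Ba]Cl | intermediate
22 | (2E,6Z,11R)-1-[5-(tert-butyldimethylsilyloxy)-2-methoxy-3-methylphenyl]-11-(2-methoxy-5,5-dimethyloxolan-2-yl)-3,7-dimethyldodeca-2,6-dien-5-ol (epimers at C5 and ketal carbon) | COc1c(C)cc(O[Si](C)(C)C(C)(C)C)cc1C/C=C(\C)CC(O)/C=C(/C)CCC[C@@H](C)C1(OC)CCC(C)(C)O1 | intermediate
23 | (2E,6Z,11R)-1-[5-(tert-butyldimethylsilyloxy)-2-methoxy-3-methylphenyl]-11-(2-methoxy-5,5-dimethyloxolan-2-yl)-3,7-dimethyldodeca-2,6-dien-5-one (both ketal epimers) | COc1c(C)cc(O[Si](C)(C)C(C)(C)C)cc1C/C=C(\C)CC(=O)/C=C(/C)CCC[C@@H](C)C1(OC)CCC(C)(C)O1 | intermediate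
24 | (2E,6Z,11R)-15-hydroxy-1-(5-hydroxy-2-methoxy-3-methylphenyl)-3,7,11,15-tetramethylhexadeca-2,6-diene-5,12-dione | COc1c(C)cc(O)cc1C/C=C(\C)CC(=O)/C=C(/C)CCC[C@@H](C)C(=O)CCC(C)(C)O | target

## Step count and risks

Total steps: 14. Longest linear sequence: 9 (steps 1, 2, 3, 4, 6, 7, 12, 13, 14).

**Step 3 (the proposed aerobic δ-ketonization).** Likely failures are chlorine-radical or peroxyl attack on the vinyl group, β-scission of the tertiary alkoxy radical, and some ε-attack at C11–H. Product 5 can also be over-oxidized, because its alkoxy radical has no δ-hydrogen left; hence the limited conversion. The fallback uses known chemistry, a C–N relay in place of O2. It sets out from 3: NOCl/pyridine at −20 °C gives the tertiary nitrite (6S)-2,6-dimethylnon-8-en-2-yl nitrite F1. Pyrex-filtered mercury-lamp photolysis in benzene (Barton reaction) moves NO to C12 by the same 1,5-hydrogen transfer, and the C-nitroso compound tautomerizes to the oxime (6R)-5-(hydroxyimino)-2,6-dimethylnon-8-en-2-ol F2. Reductive deoximation with aqueous TiCl3/NH4OAc gives 5, where the route is rejoined.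

**Step 12 (allylbarium addition).** Likely failures are loss of α-selectivity or E geometry, proton transfer from the benzylic-allylic C1–H to the allylbarium, and Z→E drift of enal 12. The fallback is a sulfone route. It sets out from 20 (and uses 12): PhSO2Na in DMF gives the allyl sulfone tert-butyl{4-methoxy-3-methyl-5-[(2E)-3-methyl-4-(phenylsulfonyl)but-2-en-1-yl]phenoxy}dimethylsilane F3. Its much less basic α-sulfonyl anion (n-BuLi, THF, −78 °C) adds to 12 to give the β-hydroxy sulfone (2E,6Z,11R)-1-[5-(tert-butyldimethylsilyloxy)-2-methoxy-3-methylphenyl]-11-(2-methoxy-5,5-dimethyloxolan-2-yl)-3,7-dimethyl-4-(phenylsulfonyl)dodeca-2,6-dien-5-ol F4. Dess–Martin oxidation gives the β-keto sulfone (2E,6Z,11R)-1-[5-(tert-butyldimethylsilyloxy)-2-methoxy-3-methylphenyl]-11-(2-methoxy-5,5-dimethyloxolan-2-yl)-3,7-dimethyl-4-(phenylsulfonyl)dodeca-2,6-dien-5-one F5. SmI2 in THF/MeOH at −78 °C removes the sulfonyl group and returns to the route at 23.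

**Step 2 (site-selective hydration).** The likely failure is partial hydration of the vinyl group. The fallback sets out from 2: m-CPBA (1.0 equiv, CH2Cl2, 0 °C) epoxidizes only the trisubstituted alkene to 2,2-dimethyl-3-[(3S)-3-methylhex-5-en-1-yl]oxirane F6. LiAlH4 in THF opens it at the less substituted carbon and gives 3, where the route is rejoined.

## Further compounds

F1 | step 3 | (6S)-2,6-dimethylnon-8-en-2-yl nitrite | C=CC[C@@H](C)CCCC(C)(C)ON=O
F2 | step 3 | (6R)-5-(hydroxyimino)-2,6-dimethylnon-8-en-2-ol | C=CC[C@@H](C)C(=NO)CCC(C)(C)O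
F3 | step 12 | tert-butyl{4-methoxy-3-methyl-5-[(2E)-3-methyl-4-(phenylsulfonyl)but-2-en-1-yl]phenoxy}dimethylsilane | COc1c(C)cc(O[Si](C)(C)C(C)(C)C)cc1C/C=C(\C)CS(=O)(=O)c1ccccc1
F4 | step 12 | (2E,6Z,11R)-1-[5-(tert-butyldimethylsilyloxy)-2-methoxy-3-methylphenyl]-11-(2-methoxy-5,5-dimethyloxolan-2-yl)-3,7-dimethyl-4-(phenylsulfonyl)dodeca-2,6-dien-5-ol (diastereomer mixture) | COc1c(C)cc(O[Si](C)(C)C(C)(C)C)cc1C/C=C(\C)C(C(O)/C=C(/C)CCC[C@@H](C)C2(OC)CCC(C)(C)O2)S(=O)(=O)c1ccccc1
F5 | step 12 | (2E,6Z,11R)-1-[5-(tert-butyldimethylsilyloxy)-2-methoxy-3-methylphenyl]-11-(2-methoxy-5,5-dimethyloxolan-2-yl)-3,7-dimethyl-4-(phenylsulfonyl)dodeca-2,6-dien-5-one (diastereomer mixture) | COc1c(C)cc(O[Si](C)(C)C(C)(C)C)cc1C/C=C(\C)C(C(=O)/C=C(/C)CCC[C@@H](C)C2(OC)CCC(C)(C)O2)S(=O)(=O)c1ccccc1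
F6 | step 2 | 2,2-dimethyl-3-[(3S)-3-methylhex-5-en-1-yl]oxirane (both epoxide epimers) | C=CC[C@@H](C)CCC1OC1(C)C
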